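The two aryl–CH2 bonds at C6 and C8 of ring A are taken back to oxygen. Ring A is a phloroglucinol nucleus in which both prenylated carbons sit ortho to a ring oxygen, and the threefold symmetry of phloroglucinol makes its unsubstituted ring positions interchangeable. Heating 3,5-bis(2-methylbut-3-en-2-yloxy)phenol, a phloroglucinol with two tertiary allyl (reverse-prenyl) ethers and one free hydroxyl, should bring about two aromatic [3,3] shifts and give 2,4-diprenylphloroglucinol as a single regioisomer in one operation. The last ring CH then receives the acetyl group, the derived chromone is arylated enantioselectively at C2 by a ring B boronic acid, and the acetal protecting groups are removed.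

Key step: step 3

Remark: flavanone numbering is used for the target (ring B primed); 3-chloro-3-methylbut-1-yne is taken as a purchased reagent; the antipodes of the diene ligand (step 11) and of the ruthenium catalyst (fallback for step 11) are assigned by analogy with cyclic enones and chroman-4-ones and would be confirmed on the first run.

Step 1
Reactants: 1 phloroglucinol (benzene-1,3,5-triol); 2 3-chloro-3-methylbut-1-yne
Product: 3 3,5-bis(2-methylbut-3-yn-2-yloxy)phenol
Conditions: CuCl2·2H2O (1 mol%), DBU (2.3 equiv), MeCN, −5 → 0 °C, 2 (2.1 equiv) added slowly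
Reagents that add atoms: none
Why: Copper-catalysed propargylic etherification of a phenol (divalent copper chloride with DBU) activates the tertiary chloride through a copper acetylide so that the phenoxide attacks at oxygen where SN2 alkylation would fail; the three hydroxyls are equivalent, so about two equivalents of 2 are used and the much more polar mono-ether is separated and resubmitted.

Step 2
Reactants: 3 3,5-bis(2-methylbut-3-yn-2-yloxy)phenol
Product: 4 3,5-bis(2-methylbut-3-en-2-yloxy)phenol
Conditions: H2 (1 atm), Pd/CaCO3 poisoned with Pb(OAc)2, quinoline, EtOAc, rt, stopped after uptake of 2 equiv H2; product kept cold and used at once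
Reagents that add atoms: none
Why: Lindlar semi-hydrogenation should reduce each terminal alkyne to the vinyl group and stop there on the poisoned palladium surface, while the neutral room-temperature conditions leave the tertiary aryl ethers and the phenol untouched.

Step 3
Reactants: 4 3,5-bis(2-methylbut-3-en-2-yloxy)phenol
Product: 7 2,4-bis(3-methylbut-2-enyl)benzene-1,3,5-triol, via 2-prenyl mono-ether 5 (not isolated), via 4-prenyl mono-ether 6 (not isolated)
Conditions: degassed toluene, N,N-diethylaniline (0.2 equiv), 110 °C, Ar, sealed vessel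
Reagents that add atoms: none
Why: Each aryl 1,1-dimethylallyl ether of 4 undergoes a concerted suprafacial [3,3] sigmatropic shift through a chair-like six-membered transition state in which the terminal vinyl CH2 bonds to an ortho ring carbon as the O–C(CH3)2 bond breaks, so the allyl unit is inverted and the tertiary ether emerges as a normal prenyl group, after which enolisation restores the aromatic ring. The closest known reaction type is the aromatic Claisen rearrangement of aryl reverse-prenyl ethers to ortho-prenylphenols, here run twice on one ring. No ring is closed and no stereocentre is formed. The first shift can give 5 or 6, but because the free ring positions of the phloroglucinol nucleus are interchangeable, the second shift should convert both into the same triol 7, so regiochemistry needs no control. What must be secured is ortho [3,3] migration over heterolysis of the tertiary C–O bond (loss of isoprene, chroman closure) and over para migration: the gem-dimethyl group lowers the barrier enough for 110 °C, the degassed, non-polar, amine-buffered medium gives the ionic pathways neither acid nor polar support, and in 6 a shift onto the already prenylated ortho carbon is reversible and drains through the free ortho carbon.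

Step 4
Reactants: 7 2,4-bis(3-methylbut-2-enyl)benzene-1,3,5-triol (used crude, under Ar)
Product: 8 1,3,5-tris(methoxymethoxy)-2,4-bis(3-methylbut-2-enyl)benzene
Conditions: MOMCl (4.5 equiv), i-Pr2NEt, n-Bu4NI (cat.), CH2Cl2, 0 → 40 °C
Reagents that add atoms: chloromethyl methyl ether (MOMCl), COCCl
Why: Williamson-type O-alkylation of the three phenols with a hard alkoxymethyl chloride under amine base should give the tris-acetal, which masks the air-sensitive triol and places two ortho-directing groups around the last ring CH.

Step 5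
Reactants: 8 1,3,5-tris(methoxymethoxy)-2,4-bis(3-methylbut-2-enyl)benzene
Product: 11 1-[2,4,6-tris(methoxymethoxy)-3,5-bis(3-methylbut-2-enyl)phenyl]ethanone, via aryllithium 9 (not isolated), via tetrahedral lithium adduct 10 (not isolated)
Conditions: n-BuLi, TMEDA, THF, −20 → 0 °C; MeC(O)N(OMe)Me, −78 → 0 °C; aq. NH4Cl
Reagents that add atoms: N-methoxy-N-methylacetamide, CC(=O)N(C)OC
Why: Directed ortho-metalation followed by Weinreb ketone synthesis should work because the only ring hydrogen lies between two lithium-chelating methoxymethoxy groups, so deprotonation there should outrun lateral metalation of the prenyl CH2 groups, and the chelated adduct 10 holds back over-addition until work-up.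

Step 6
Reactants: 11 1-[2,4,6-tris(methoxymethoxy)-3,5-bis(3-methylbut-2-enyl)phenyl]ethanone
Product: 12 1-[2-hydroxy-4,6-bis(methoxymethoxy)-3,5-bis(3-methylbut-2-enyl)phenyl]ethanone
Conditions: HCl (0.3 M, from AcCl) in MeOH–THF, 0 °C → rt, quenched with NaHCO3 at the mono-cleavage stage
Reagents that add atoms: none
Why: Carbonyl-assisted selective acetal methanolysis should stop at the mono-phenol because an ether ortho to the acetyl group is cleaved fastest (the carbonyl relays the proton) and the freed phenol then locks the carbonyl in a hydrogen bond that deactivates the second ortho ether; the two ortho ethers are equivalent, so either gives 12.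

Step 7
Reactants: 12 1-[2-hydroxy-4,6-bis(methoxymethoxy)-3,5-bis(3-methylbut-2-enyl)phenyl]ethanone
Product: 14 5,7-bis(methoxymethoxy)-6,8-bis(3-methylbut-2-enyl)-4H-chromen-4-one, via enaminone 13 (not isolated)
Conditions: Me2NCH(OMe)2, toluene, 100 °C; concentrate; AcOH, CH2Cl2, rt
Reagents that add atoms: N,N-dimethylformamide dimethyl acetal, COC(OC)N(C)C
Why: In the enaminone route to chromones the methyl ketone condenses with the formamide acetal to the β-dimethylamino enone 13, and mild acid then triggers conjugate addition of the ortho phenol and loss of dimethylamine to close the pyranone ring, conditions the remaining acetals and the prenyl groups should tolerate.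

Step 8
Reactants: 15 4-bromoresorcinol (4-bromobenzene-1,3-diol); 16 prenal (3-methylbut-2-enal)
Product: 17 6-bromo-2,2-dimethyl-2H-chromen-7-ol
Conditions: ethylenediammonium diacetate (20 mol%), toluene, reflux
Reagents that add atoms: none
Why: Amine-salt-catalysed chromenylation of a resorcinol with an enal (condensation at a ring carbon ortho to a hydroxyl, dehydration, 6π oxa-electrocyclisation) should occur at C6 of 15, which is ortho to one hydroxyl, para to the other and unflanked as is the reactive carbon of resorcinol itself, while the bromine marks the future C1′ and blocks the position where a second annulation would otherwise start.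

Step 9
Reactants: 17 6-bromo-2,2-dimethyl-2H-chromen-7-ol
Product: 18 6-bromo-7-(methoxymethoxy)-2,2-dimethyl-2H-chromene
Conditions: MOMCl, i-Pr2NEt, CH2Cl2, 0 °C → rt
Reagents that add atoms: chloromethyl methyl ether (MOMCl), COCCl
Why: Base-mediated O-alkylation of the single phenol gives an acetal that survives organolithium and rhodium chemistry and is cleaved together with the ring A acetals at the end.

Step 10
Reactants: 18 6-bromo-7-(methoxymethoxy)-2,2-dimethyl-2H-chromene
Product: 21 [7-(methoxymethoxy)-2,2-dimethyl-2H-chromen-6-yl]boronic acid, via aryllithium 19 (not isolated), via lithium triisopropoxyborate 20 (not isolated)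
Conditions: n-BuLi, THF, −78 °C; B(OiPr)3, −78 °C → rt; aq. NH4Cl
Reagents that add atoms: triisopropyl borate, CC(C)OB(OC(C)C)OC(C)C; water, O
Why: Bromine–lithium exchange at −78 °C is faster than any deprotonation, the aryllithium 19 is trapped by the borate ester as the ate complex 20, and buffered aqueous hydrolysis should release the boronic acid without touching the acetal or the chromene.

Step 11
Reactants: 14 5,7-bis(methoxymethoxy)-6,8-bis(3-methylbut-2-enyl)-4H-chromen-4-one; 21 [7-(methoxymethoxy)-2,2-dimethyl-2H-chromen-6-yl]boronic acid (2.5 equiv)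
Product: 22 (2S)-5,7-bis(methoxymethoxy)-2-[7-(methoxymethoxy)-2,2-dimethyl-2H-chromen-6-yl]-6,8-bis(3-methylbut-2-enyl)-2,3-dihydro-4H-chromen-4-one
Conditions: [RhCl(C2H4)2]2 (3 mol%), (1S,4S)-2,5-diphenylbicyclo[2.2.2]octa-2,5-diene (6.6 mol%), aq. K3PO4 (0.5 equiv), toluene–H2O, 40 °C
Reagents that add atoms: none
Why: In this Hayashi–Miyaura asymmetric 1,4-addition with a monovalent rhodium–chiral diene catalyst, transmetalation gives an aryl–rhodium species, the C2=C3 bond of the chromone inserts with the aryl group delivered to the Re face of C2 under control of the C2-symmetric diene (setting 2S), and protonolysis of the rhodium enolate releases the flavanone, while the cool, weakly basic medium should avoid ring-opening of the product and leave the isolated alkenes alone.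

Step 12
Reactants: 22 (2S)-5,7-bis(methoxymethoxy)-2-[7-(methoxymethoxy)-2,2-dimethyl-2H-chromen-6-yl]-6,8-bis(3-methylbut-2-enyl)-2,3-dihydro-4H-chromen-4-one
Product: 23 euchrenone a3
Conditions: HCl (1 M, from AcCl) in MeOH–THF, 0 °C → rt, monitored, NaHCO3 quench
Reagents that add atoms: none
Why: Acid-catalysed methanolysis of the three aryl methoxymethyl acetals under dilute, cool conditions should free the 5-, 7- and 2′-hydroxyls without ionising the benzylic C2–O1 bond (so the 2S centre is kept), protonating the chromene C3=C4 bond or closing the prenyl groups onto neighbouring hydroxyls.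

Compound list
1 | phloroglucinol (benzene-1,3,5-triol) | Oc1cc(O)cc(O)c1 | starting material
2 | 3-chloro-3-methylbut-1-yne | CC(C)(Cl)C#C | starting material
3 | 3,5-bis(2-methylbut-3-yn-2-yloxy)phenol | Oc1cc(OC(C)(C)C#C)cc(OC(C)(C)C#C)c1 | intermediate
4 | 3,5-bis(2-methylbut-3-en-2-yloxy)phenol | Oc1cc(OC(C)(C)C=C)cc(OC(C)(C)C=C)c1 | intermediate
5 | 5-(2-methylbut-3-en-2-yloxy)-2-(3-methylbut-2-enyl)benzene-1,3-diol | CC(C)=CCc1c(O)cc(OC(C)(C)C=C)cc1O | intermediate
6 | 5-(2-methylbut-3-en-2-yloxy)-4-(3-methylbut-2-enyl)benzene-1,3-diol | CC(C)=CCc1c(O)cc(O)cc1OC(C)(C)C=C | intermediate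
7 | 2,4-bis(3-methylbut-2-enyl)benzene-1,3,5-triol | CC(C)=CCc1c(O)cc(O)c(CC=C(C)C)c1O | intermediate
8 | 1,3,5-tris(methoxymethoxy)-2,4-bis(3-methylbut-2-enyl)benzene | COCOc1cc(OCOC)c(CC=C(C)C)c(OCOC)c1CC=C(C)C | intermediate
9 | [2,4,6-tris(methoxymethoxy)-3,5-bis(3-methylbut-2-enyl)phenyl]lithium | [Li]c1c(OCOC)c(CC=C(C)C)c(OCOC)c(CC=C(C)C)c1OCOC | intermediate
10 | lithium 1-[methoxy(methyl)amino]-1-[2,4,6-tris(methoxymethoxy)-3,5-bis(3-methylbut-2-enyl)phenyl]ethanolate | [Li+].CC([O-])(N(C)OC)c1c(OCOC)c(CC=C(C)C)c(OCOC)c(CC=C(C)C)c1OCOC | intermediate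
11 | 1-[2,4,6-tris(methoxymethoxy)-3,5-bis(3-methylbut-2-enyl)phenyl]ethanone | CC(=O)c1c(OCOC)c(CC=C(C)C)c(OCOC)c(CC=C(C)C)c1OCOC | intermediate
12 | 1-[2-hydroxy-4,6-bis(methoxymethoxy)-3,5-bis(3-methylbut-2-enyl)phenyl]ethanone | CC(=O)c1c(O)c(CC=C(C)C)c(OCOC)c(CC=C(C)C)c1OCOC | intermediate
13 | (E)-3-(dimethylamino)-1-[2-hydroxy-4,6-bis(methoxymethoxy)-3,5-bis(3-methylbut-2-enyl)phenyl]prop-2-en-1-one | CN(C)/C=C/C(=O)c1c(O)c(CC=C(C)C)c(OCOC)c(CC=C(C)C)c1OCOC | intermediate
14 | 5,7-bis(methoxymethoxy)-6,8-bis(3-methylbut-2-enyl)-4H-chromen-4-one | O=C1C=COc2c1c(OCOC)c(CC=C(C)C)c(OCOC)c2CC=C(C)C | intermediate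
15 | 4-bromoresorcinol (4-bromobenzene-1,3-diol) | Oc1ccc(Br)c(O)c1 | starting material
16 | prenal (3-methylbut-2-enal) | CC(C)=CC=O | starting material
17 | 6-bromo-2,2-dimethyl-2H-chromen-7-ol | CC1(C)C=Cc2cc(Br)c(O)cc2O1 | intermediate
18 | 6-bromo-7-(methoxymethoxy)-2,2-dimethyl-2H-chromene | CC1(C)C=Cc2cc(Br)c(OCOC)cc2O1 | intermediate
19 | [7-(methoxymethoxy)-2,2-dimethyl-2H-chromen-6-yl]lithium | [Li]c1cc2C=CC(C)(C)Oc2cc1OCOC | intermediate
20 | lithium [7-(methoxymethoxy)-2,2-dimethyl-2H-chromen-6-yl]tri(propan-2-yloxy)borate | [Li+].CC(C)O[B-](OC(C)C)(OC(C)C)c1cc2C=CC(C)(C)Oc2cc1OCOC | intermediate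
21 | [7-(methoxymethoxy)-2,2-dimethyl-2H-chromen-6-yl]boronic acid | OB(O)c1cc2C=CC(C)(C)Oc2cc1OCOC | intermediate
22 | (2S)-5,7-bis(methoxymethoxy)-2-[7-(methoxymethoxy)-2,2-dimethyl-2H-chromen-6-yl]-6,8-bis(3-methylbut-2-enyl)-2,3-dihydro-4H-chromen-4-one | CC(C)=CCc1c(OCOC)c(CC=C(C)C)c2c(c1OCOC)C(=O)C[C@@H](c1cc3c(cc1OCOC)OC(C)(C)C=C3)O2 | intermediate
23 | euchrenone a3, (2S)-5,7-dihydroxy-2-(7-hydroxy-2,2-dimethyl-2H-chromen-6-yl)-6,8-bis(3-methylbut-2-enyl)-2,3-dihydro-4H-chromen-4-one | CC(C)=CCc1c(O)c(CC=C(C)C)c2c(c1O)C(=O)C[C@@H](c1cc3c(cc1O)OC(C)(C)C=C3)O2 | target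

Total steps: 12. Longest linear sequence: 9 steps (steps 1–7, 11 and 12); the ring B branch is 3 steps (8–10).

Steps most likely to fail

Step 11. Insertion of the hindered, electron-rich chromone into the aryl–rhodium bond may be slower than protodeboronation of the ortho-alkoxy boronic acid, or the ortho substituent may lower facial selectivity. The fallback builds the heterocycle by condensation and sets C2 by kinetic resolution; it sets out from 12 and 18 and rejoins at 22. Bromide 18 is converted to aryllithium 19 (n-BuLi, THF, −78 °C), and DMF gives the lithium hemiaminal adduct F1, which hydrolyses on work-up to 7-(methoxymethoxy)-2,2-dimethyl-2H-chromene-6-carbaldehyde F2. Claisen–Schmidt condensation of 12 with F2 (KOH, EtOH–H2O, rt) should give the 2′-hydroxychalcone F3, and NaOAc in refluxing EtOH should close it by intramolecular oxa-Michael addition to the racemic flavanone F4. Asymmetric transfer hydrogenation with RuCl(p-cymene)[(R,R)-TsDPEN] (HCO2H–Et3N, EtOAc, rt, run to just past half conversion) is expected to reduce the 2R ketone to the cis-flavan-4-ol F5, which is removed by chromatography, and to leave the 2S ketone 22.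

Step 12. Acid may ionise the C2–O1 bond, which is benzylic to the 2′,4′-dioxygenated ring and whose ionisation would erode the 2S configuration; it may also protonate the electron-rich chromene double bond or cyclise a prenyl group onto a freed hydroxyl. The fallback replaces protic solvolysis by a two-stage exchange of protecting groups; it sets out from 22 and ends at 23. TMSOTf with 2,2′-bipyridyl in MeCN at 0 °C should transfer the three aryl acetals into aryl silyl ethers without free Brønsted acid, giving the tris(trimethylsilyl) ether F6. Addition of water at rt then hydrolyses the labile aryl silyl ethers to 23.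

Step 1. Etherification of three equivalent hydroxyls may spread the material over mono-, bis- and tris-ethers so that little of the bis-ether is obtained per pass. The fallback moves the statistics to the cheapest reagent and makes the etherification exhaustive; it sets out from 1 and rejoins at 3. With 1 in threefold excess, TIPSCl (1 equiv) and imidazole in DMF at 0 °C should give mainly 5-[tri(propan-2-yl)silyloxy]benzene-1,3-diol F7, the surplus 1 being washed out with water. Both remaining hydroxyls are etherified with an excess of 2 (CuCl2·2H2O, DBU, MeCN, 0 °C) to the silyl bis-propargyl ether F8. n-Bu4NF in THF at 0 °C then removes the silyl group to give 3.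

Further compounds
F1 | step 11 | lithium (dimethylamino)[7-(methoxymethoxy)-2,2-dimethyl-2H-chromen-6-yl]methanolate | [Li+].CN(C)C([O-])c1cc2C=CC(C)(C)Oc2cc1OCOC
F2 | step 11 | 7-(methoxymethoxy)-2,2-dimethyl-2H-chromene-6-carbaldehyde | COCOc1cc2OC(C)(C)C=Cc2cc1C=O
F3 | step 11 | (E)-1-[2-hydroxy-4,6-bis(methoxymethoxy)-3,5-bis(3-methylbut-2-enyl)phenyl]-3-[7-(methoxymethoxy)-2,2-dimethyl-2H-chromen-6-yl]prop-2-en-1-one | COCOc1cc2OC(C)(C)C=Cc2cc1/C=C/C(=O)c1c(O)c(CC=C(C)C)c(OCOC)c(CC=C(C)C)c1OCOC
F4 | step 11 | rac-5,7-bis(methoxymethoxy)-2-[7-(methoxymethoxy)-2,2-dimethyl-2H-chromen-6-yl]-6,8-bis(3-methylbut-2-enyl)-2,3-dihydro-4H-chromen-4-one | CC(C)=CCc1c(OCOC)c(CC=C(C)C)c2c(c1OCOC)C(=O)CC(c1cc3c(cc1OCOC)OC(C)(C)C=C3)O2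
F5 | step 11 | (2R,4R)-5,7-bis(methoxymethoxy)-2-[7-(methoxymethoxy)-2,2-dimethyl-2H-chromen-6-yl]-6,8-bis(3-methylbut-2-enyl)-3,4-dihydro-2H-chromen-4-ol | CC(C)=CCc1c(OCOC)c(CC=C(C)C)c2c(c1OCOC)[C@H](O)C[C@H](c1cc3c(cc1OCOC)OC(C)(C)C=C3)O2
F6 | step 12 | (2S)-2-[2,2-dimethyl-7-(trimethylsilyloxy)-2H-chromen-6-yl]-6,8-bis(3-methylbut-2-enyl)-5,7-bis(trimethylsilyloxy)-2,3-dihydro-4H-chromen-4-one | CC(C)=CCc1c(O[Si](C)(C)C)c(CC=C(C)C)c2c(c1O[Si](C)(C)C)C(=O)C[C@@H](c1cc3c(cc1O[Si](C)(C)C)OC(C)(C)C=C3)O2
F7 | step 1 | 5-[tri(propan-2-yl)silyloxy]benzene-1,3-diol | CC(C)[Si](Oc1cc(O)cc(O)c1)(C(C)C)C(C)C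
F8 | step 1 | [3,5-bis(2-methylbut-3-yn-2-yloxy)phenoxy]tri(propan-2-yl)silane | CC(C)[Si](Oc1cc(OC(C)(C)C#C)cc(OC(C)(C)C#C)c1)(C(C)C)C(C)C
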